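| flask | solid substrate | gas | remark | time |
|---|---|---|---|---|
| east | 0.23 M | 59 mM (held) | run made earlier |  |
| west | 0.80 M | 59 mM (held) | run made earlier |  |
| zeta | 0.30 M | 59 mM (held) |  | 40 h |
| delta | 1.0 M | 59 mM (held) |  | 40 h |

- east (time / h: target / %): 2.50: 2.7; 5.00: 5.8; 12.0: 16.2; 30.0: 17.5
- west (time / h: target / %): 8.00: 2.6; 15.0: 6.2; 20.0: 8.0; 30.0: 12.2

(scatter of a reading: 0.3 percentage points)

- as a solid, counted per litre of solution: solid substrate
- at the start none of reagent is dissolved
- reactions considered so far: starting material + reagent -> target; starting material + reagent -> isomer of the product; gas <-> reagent; solid substrate <-> starting material; starting material + reagent -> second isomer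
- at the start none of the solid substrate is in solution
- what has only dissolved of solid substrate counts as not reacted

- which one finishes higher in amount of target, in percent of the solid substrate charged ("neither" within 2 percentage points) (zeta / delta / neither)
- amount of target at the end, in percent of the solid substrate charged, zeta
- amount of target at the end, in percent of the solid substrate charged, delta

Start from a ratio: east's target climbs by a fraction 0.0149 h⁻¹ of its charge per hour, west's by 0.00436 h⁻¹. That is a ratio of 3.42, close to the inverse ratio of the charges, 3.48. Take the steps in solution as steady, then, and reckon with one pace for both runs, read from west as 3.49 mM h⁻¹ of target after a lag of 2.04 h.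

Turn the time first. By hand, hours past the end of the solid should add little, and east gains 1.3 percentage points between 12.0 h and 30.0 h. Take its last reading, 17.5%, as the ceiling (the selectivity to target).

Turn the charge next. By hand, more solid keeps the pace and lowers the percentage reached at a given hour, and at 30.0 h west stands at 12.2% against east's 17.5%.

Join the two in the clearing time, charge times ceiling over pace. My reckoning gives 15.0 h for zeta, so zeta reaches the ceiling within 40 h. It gives 50.1 h for delta, and with the lag that is longer than 40 h, so my reckoning puts delta at 13.3%.

The forecast says zeta, with 17.5% for zeta and 13% for delta: “This looks zero-order in solid”.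

The flask gives zeta: 17.6% for zeta and 13.3% for delta.

    starting material + reagent → target (k = 0.0920 M⁻¹ min⁻¹)
    starting material + reagent → isomer of the product (k = 0.290 M⁻¹ min⁻¹)
    gas ⇌ reagent, rate k3*(csat - [reagent]) (kL = 0.0150 min⁻¹)
    solid substrate ⇌ starting material, rate k4*(cs4 - [starting material]) while solid is left; crystals form when [starting material] > cs4 (solubility = 0.150 M, k = 0.00240 min⁻¹)
    starting material + reagent → second isomer (k = 0.140 M⁻¹ min⁻¹)

At 40.0 h delta still holds 22.9% as solid substrate, and left until 400 h it reaches 17.6% beside zeta's 17.6%, which would make the answer neither. Now take a neighbour of zeta charged with 1.2 M. Its clearing time is 60.2 h, which puts it at 11.0%. The neighbour holds 11.1% of target at 40.0 h.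

All runs are simulated for substances that don't exist, noise included.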